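**Retrosynthetic overview** (labdane numbering)
1. Target ⇒ malonic acid + (E)-allylic alcohol 21; 21 ⇒ terminal alkyne 18 (methylalumination/hydroxymethylation builds C13=C14 and C15).
2. C7=C8–CH3 of 18 ⇒ ketone 14 (enol triflate, iron-catalysed methylation).
3. Ring B of 14 ⇒ trans-hydrindanone 6 + gem-dibromide 9: one-carbon ring expansion in which the carbenoid carbon (future C9, carrying C11–C14) is inserted between C=O and the quaternary carbon by a 1,2-shift of that carbon.
4. 6 ⇒ 2-methylcyclopent-2-en-1-one 1: enantioselective conjugate prenylation (C4–C5 bond), anti-allylation (quaternary C10), ring-closing metathesis and hydrogenation.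
5. Ring order: five-membered ring (already in 1) → ring A (metathesis) → ring B (ring expansion of the five-membered ring).

Assumption: 1, 7 (pent-4-yn-1-ol carrying a trimethylsilyl protecting group) and 22 are purchased; the antipode of the chiral catalyst in step 1 is chosen by screening so that the 3S adduct is formed.

**Step 1**
Reactants: 1 2-methylcyclopent-2-en-1-one
Product: 4 (2S,3S)-2-allyl-2-methyl-3-(2-methylbut-3-en-2-yl)cyclopentan-1-one, via silyl enol ether 2 (not isolated), via lithium enolate 3 (not isolated)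
Conditions: prenylSiMe3 (1.5 equiv), chiral BINOL-derived N-triflyl imidodiphosphorimidate Brønsted acid (IDPi, 2 mol %), toluene, −60 °C; then MeLi, THF, 0 °C; then allyl bromide, DMPU, −78 °C → rt
Reagents that add atoms: (3-methylbut-2-en-1-yl)trimethylsilane, C[Si](C)(C)CC=C(C)C; allyl bromide, C=CCBr
Why: Proposed new method: the allylsilane silylates the acid to a chiral silylium Lewis acid that O-silylates enone 1, and the prenylsilane then attacks the β-carbon through its dimethyl-substituted γ-carbon (Hosomi–Sakurai conjugate allylation) inside the chiral anion pocket, which sets C-3 (S) and returns the silyl group to oxygen as enol ether 2; lithium enolate 3 (from 2 and MeLi) is then allylated anti to the bulky tert-alkyl group, which sets the quaternary C-2 (S); the closest known reactions are the TiCl4-promoted conjugate prenylation of enones with this silane and silylium–imidodiphosphorimidate-catalysed Mukaiyama–Michael and aldehyde Sakurai additions.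

**Step 2**
Reactants: 4 (2S,3S)-2-allyl-2-methyl-3-(2-methylbut-3-en-2-yl)cyclopentan-1-one
Product: 6 (3aS,7aS)-4,4,7a-trimethyloctahydro-1H-inden-1-one, via hexahydroindenone 5 (not isolated)
Conditions: second-generation Grubbs catalyst RuCl2(=CHPh)(PCy3)(H2IMes) (3 mol %), toluene, 60 °C; then palladium on carbon (Pd/C, 10 wt %), H2 (1 atm), EtOAc, rt
Reagents that add atoms: none
Why: Ring-closing metathesis of the trans-disposed allyl and 1,1-dimethylallyl groups (closure helped by the gem-dimethyl group) gives the trans-fused cyclohexene 5, and hydrogenation of its disubstituted alkene leaves the ketone and both stereocentres untouched.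

**Step 3**
Reactants: 7 5-(trimethylsilyl)pent-4-yn-1-ol
Product: 8 5-(trimethylsilyl)pent-4-ynal
Conditions: Dess–Martin periodinane, CH2Cl2, 0 °C → rt
Reagents that add atoms: none
Why: Dess–Martin oxidation stops at the aldehyde and does not touch the silylalkyne.

**Step 4**
Reactants: 8 5-(trimethylsilyl)pent-4-ynal
Product: 9 (5,5-dibromopent-1-yn-1-yl)trimethylsilane
Conditions: (PhO)3P, Br2, CH2Cl2, −78 °C; then Et3N, 8, −78 °C → rt
Reagents that add atoms: bromine, BrBr
Why: The preformed bromotriphenoxyphosphonium bromide converts the aldehyde C=O into CBr2 (deoxygenative gem-dibromination), and no free bromine is left to attack the alkyne.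

**Step 5**
Reactants: 6 (3aS,7aS)-4,4,7a-trimethyloctahydro-1H-inden-1-one; 9 (5,5-dibromopent-1-yn-1-yl)trimethylsilane
Product: 14 (1R,4aS,8aS)-5,5,8a-trimethyl-1-[4-(trimethylsilyl)but-3-yn-1-yl]octahydronaphthalen-2(1H)-one, via lithiated dibromide 10 (not isolated), via lithium alkoxide 11 (not isolated), via oxido carbenoid 12 (not isolated), via lithium enolate 13 (not isolated)
Conditions: 9, LiN(i-Pr)2, THF, −95 °C; 6, −95 → −78 °C; n-BuLi (2 equiv), −95 → 0 °C; aq NH4Cl, −78 °C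
Reagents that add atoms: none
Why: Nozaki–Yamamoto β-oxido carbenoid ring enlargement: 10 adds to the ketone (the same unit as a 17-oxo steroid), Br/Li exchange gives 12, and loss of LiBr drives a pinacol-type 1,2-shift in which the more substituted, electron-rich ring-fusion carbon is expected to migrate with retention, giving the six-membered enolate 13; protonation of 13 opposite the axial angular methyl places the side chain equatorial (1R), which is also the thermodynamic epimer.

**Step 6**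
Reactants: 14 (1R,4aS,8aS)-5,5,8a-trimethyl-1-[4-(trimethylsilyl)but-3-yn-1-yl]octahydronaphthalen-2(1H)-one
Product: 16 (1R,4aS,8aS)-5,5,8a-trimethyl-1-[4-(trimethylsilyl)but-3-yn-1-yl]-1,4,4a,5,6,7,8,8a-octahydronaphthalen-2-yl trifluoromethanesulfonate, via potassium enolate 15 (not isolated)
Conditions: KN(SiMe3)2, THF, −78 °C; PhNTf2, −78 → 0 °C
Reagents that add atoms: N-phenylbis(trifluoromethanesulfonimide), O=S(=O)(N(c1ccccc1)S(=O)(=O)C(F)(F)F)C(F)(F)F
Why: Kinetic deprotonation takes a proton from the unhindered C-3 methylene and not from the shielded C-1 methine next to the quaternary carbon, so O-triflation fixes the double bond at C2=C3 and leaves C-1 untouched.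

**Step 7**
Reactants: 16 (1R,4aS,8aS)-5,5,8a-trimethyl-1-[4-(trimethylsilyl)but-3-yn-1-yl]-1,4,4a,5,6,7,8,8a-octahydronaphthalen-2-yl trifluoromethanesulfonate
Product: 18 (1S,4aS,8aS)-1-(but-3-yn-1-yl)-2,5,5,8a-tetramethyl-1,4,4a,5,6,7,8,8a-octahydronaphthalene, via silylated enyne 17 (not isolated)
Conditions: MeMgBr, Fe(acac)3 (5 mol %), THF/NMP, −30 → 0 °C; then MeOH, K2CO3, rt
Reagents that add atoms: methylmagnesium bromide, C[Mg]Br
Why: Iron-catalysed Kumada-type coupling replaces the triflate by methyl without moving the double bond, and methanolysis then frees the terminal alkyne.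

**Step 8**
Reactants: 18 (1S,4aS,8aS)-1-(but-3-yn-1-yl)-2,5,5,8a-tetramethyl-1,4,4a,5,6,7,8,8a-octahydronaphthalene
Product: 21 (2E)-3-methyl-5-[(1S,4aS,8aS)-2,5,5,8a-tetramethyl-1,4,4a,5,6,7,8,8a-octahydronaphthalen-1-yl]pent-2-en-1-ol, via alkenylalane 19 (not isolated), via lithium alkenylaluminate 20 (not isolated)
Conditions: Me3Al, Cp2ZrCl2 (25 mol %), ClCH2CH2Cl, rt; then n-BuLi, THF, −78 °C; (CH2O)n, −78 °C → rt; dilute HCl
Reagents that add atoms: trimethylaluminium, C[Al](C)C; formaldehyde (as paraformaldehyde), C=O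
Why: Negishi zirconium-catalysed carboalumination adds Me and Al syn across the alkyne (Me to the internal carbon), and hydroxymethylation of the aluminate with retention gives the E-trisubstituted allylic alcohol; the ring alkene does not react.

**Step 9**
Reactants: 21 (2E)-3-methyl-5-[(1S,4aS,8aS)-2,5,5,8a-tetramethyl-1,4,4a,5,6,7,8,8a-octahydronaphthalen-1-yl]pent-2-en-1-ol; 22 malonic acid
Product: 24 3-{[(2E)-3-methyl-5-[(1S,4aS,8aS)-2,5,5,8a-tetramethyl-1,4,4a,5,6,7,8,8a-octahydronaphthalen-1-yl]pent-2-en-1-yl]oxy}-3-oxopropanoic acid, via carboxyketene 23 (not isolated)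
Conditions: malonic acid (2 equiv), DCC (1.1 equiv), MeCN, 0 °C → rt
Reagents that add atoms: none
Why: The carbodiimide dehydrates malonic acid to carboxyketene 23, which acylates the primary allylic alcohol once; the second carboxyl group is not activated, so the half ester results without touching any stereocentre.

**Compound list**
1 | 2-methylcyclopent-2-en-1-one | CC1=CCCC1=O | starting material
2 | (S)-trimethyl{[2-methyl-3-(2-methylbut-3-en-2-yl)cyclopent-1-en-1-yl]oxy}silane | C[Si](C)(C)OC1=C(C)[C@H](C(C)(C)C=C)CC1 | intermediate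
3 | lithium (S)-2-methyl-3-(2-methylbut-3-en-2-yl)cyclopent-1-en-1-olate | [Li+].[O-]C1=C(C)[C@H](C(C)(C)C=C)CC1 | intermediate
4 | (2S,3S)-2-allyl-2-methyl-3-(2-methylbut-3-en-2-yl)cyclopentan-1-one | O=C1CC[C@@H](C(C)(C)C=C)[C@@]1(CC=C)C | intermediate
5 | (3aS,7aS)-4,4,7a-trimethyl-2,3,3a,4,7,7a-hexahydro-1H-inden-1-one | O=C1CC[C@H]2C(C)(C)C=CC[C@]12C | intermediate
6 | (3aS,7aS)-4,4,7a-trimethyloctahydro-1H-inden-1-one (trans-fused) | O=C1CC[C@H]2C(C)(C)CCC[C@]12C | intermediate
7 | 5-(trimethylsilyl)pent-4-yn-1-ol | OCCCC#C[Si](C)(C)C | starting material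
8 | 5-(trimethylsilyl)pent-4-ynal | O=CCCC#C[Si](C)(C)C | intermediate
9 | (5,5-dibromopent-1-yn-1-yl)trimethylsilane | BrC(Br)CCC#C[Si](C)(C)C | intermediate
10 | [1,1-dibromo-5-(trimethylsilyl)pent-4-yn-1-yl]lithium | [Li]C(Br)(Br)CCC#C[Si](C)(C)C | intermediate
11 | lithium (3aS,7aS)-1-[1,1-dibromo-5-(trimethylsilyl)pent-4-yn-1-yl]-4,4,7a-trimethyloctahydro-1H-inden-1-olate (carbinol configuration not defined) | [Li+].[O-]C1(C(Br)(Br)CCC#C[Si](C)(C)C)CC[C@H]2C(C)(C)CCC[C@]12C | intermediate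
12 | lithium (3aS,7aS)-1-[1-bromo-1-lithio-5-(trimethylsilyl)pent-4-yn-1-yl]-4,4,7a-trimethyloctahydro-1H-inden-1-olate | [Li+].[O-]C1(C([Li])(Br)CCC#C[Si](C)(C)C)CC[C@H]2C(C)(C)CCC[C@]12C | intermediate
13 | lithium (4aS,8aS)-5,5,8a-trimethyl-1-[4-(trimethylsilyl)but-3-yn-1-yl]-3,4,4a,5,6,7,8,8a-octahydronaphthalen-2-olate | [Li+].[O-]C1=C(CCC#C[Si](C)(C)C)[C@@]2(C)CCCC(C)(C)[C@@H]2CC1 | intermediate
14 | (1R,4aS,8aS)-5,5,8a-trimethyl-1-[4-(trimethylsilyl)but-3-yn-1-yl]octahydronaphthalen-2(1H)-one | O=C1CC[C@H]2C(C)(C)CCC[C@]2(C)[C@H]1CCC#C[Si](C)(C)C | intermediate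
15 | potassium (1R,4aS,8aS)-5,5,8a-trimethyl-1-[4-(trimethylsilyl)but-3-yn-1-yl]-1,4,4a,5,6,7,8,8a-octahydronaphthalen-2-olate | [K+].[O-]C1=CC[C@H]2C(C)(C)CCC[C@]2(C)[C@H]1CCC#C[Si](C)(C)C | intermediate
16 | (1R,4aS,8aS)-5,5,8a-trimethyl-1-[4-(trimethylsilyl)but-3-yn-1-yl]-1,4,4a,5,6,7,8,8a-octahydronaphthalen-2-yl trifluoromethanesulfonate | FC(F)(F)S(=O)(=O)OC1=CC[C@H]2C(C)(C)CCC[C@]2(C)[C@H]1CCC#C[Si](C)(C)C | intermediate
17 | trimethyl{4-[(1S,4aS,8aS)-2,5,5,8a-tetramethyl-1,4,4a,5,6,7,8,8a-octahydronaphthalen-1-yl]but-1-yn-1-yl}silane | CC1=CC[C@H]2C(C)(C)CCC[C@]2(C)[C@H]1CCC#C[Si](C)(C)C | intermediate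
18 | (1S,4aS,8aS)-1-(but-3-yn-1-yl)-2,5,5,8a-tetramethyl-1,4,4a,5,6,7,8,8a-octahydronaphthalene | CC1=CC[C@H]2C(C)(C)CCC[C@]2(C)[C@H]1CCC#C | intermediate
19 | dimethyl{(1E)-2-methyl-4-[(1S,4aS,8aS)-2,5,5,8a-tetramethyl-1,4,4a,5,6,7,8,8a-octahydronaphthalen-1-yl]but-1-en-1-yl}alane | CC1=CC[C@H]2C(C)(C)CCC[C@]2(C)[C@H]1CC/C(C)=C/[Al](C)C | intermediate
20 | lithium butyl(dimethyl){(1E)-2-methyl-4-[(1S,4aS,8aS)-2,5,5,8a-tetramethyl-1,4,4a,5,6,7,8,8a-octahydronaphthalen-1-yl]but-1-en-1-yl}aluminate | CC1=CC[C@H]2C(C)(C)CCC[C@]2(C)[C@H]1CC/C(C)=C/[Al-](C)(C)CCCC.[Li+] | intermediate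
21 | (2E)-3-methyl-5-[(1S,4aS,8aS)-2,5,5,8a-tetramethyl-1,4,4a,5,6,7,8,8a-octahydronaphthalen-1-yl]pent-2-en-1-ol (labda-7,13E-dien-15-ol) | CC1=CC[C@H]2C(C)(C)CCC[C@]2(C)[C@H]1CC/C(C)=C/CO | intermediate
22 | malonic acid | OC(=O)CC(=O)O | starting material
23 | 3-oxoprop-2-enoic acid (carboxyketene) | O=C=CC(=O)O | intermediate
24 | 3-{[(2E)-3-methyl-5-[(1S,4aS,8aS)-2,5,5,8a-tetramethyl-1,4,4a,5,6,7,8,8a-octahydronaphthalen-1-yl]pent-2-en-1-yl]oxy}-3-oxopropanoic acid | CC1=CC[C@H]2C(C)(C)CCC[C@]2(C)[C@H]1CC/C(C)=C/COC(=O)CC(=O)O | target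

**Step count**
Total steps: 9. Longest linear sequence: 7 steps (1, 2, 5, 6, 7, 8, 9); steps 3 and 4 are a two-step side branch.

**Steps most likely to fail**

Step 1 (new enantioselective conjugate prenylation). The risk is low turnover with the α-methyl enone or insufficient enantioselectivity. The fallback uses only known chemistry, sets out from 1 and comes back at 4. TiCl4 (1 equiv) with the same prenylsilane in CH2Cl2 at −78 °C gives racemic 2-methyl-3-(2-methylbut-3-en-2-yl)cyclopentan-1-one F1. Thermodynamic silylation (Me3SiCl, NaI, Et3N, MeCN) gives the tetrasubstituted enol ether as the racemate, that is 2 together with (R)-trimethyl{[2-methyl-3-(2-methylbut-3-en-2-yl)cyclopent-1-en-1-yl]oxy}silane F2. MeLi then gives 3 together with lithium (R)-2-methyl-3-(2-methylbut-3-en-2-yl)cyclopent-1-en-1-olate F3, and allyl bromide gives 4 together with (2R,3R)-2-allyl-2-methyl-3-(2-methylbut-3-en-2-yl)cyclopentan-1-one F4. The racemate is resolved by Johnson's sulfoximine method: lithiated (S)-N,S-dimethyl-S-phenylsulfoximine adds to the ketone to give the diastereomers (2S,3S)-2-allyl-2-methyl-3-(2-methylbut-3-en-2-yl)-1-{[(S)-N-methyl-S-phenylsulfonimidoyl]methyl}cyclopentan-1-ol F5 and (2R,3R)-2-allyl-2-methyl-3-(2-methylbut-3-en-2-yl)-1-{[(S)-N-methyl-S-phenylsulfonimidoyl]methyl}cyclopentan-1-ol F6. These are separated on silica, and heating F5 in toluene returns enantiopure 4.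

Step 5 (ring expansion). The risks are enolisation of the hindered ketone by the bulky tertiary carbenoid and competing migration of the methylene carbon. The fallback is the selenium-based pinacol-type ring enlargement, which sets out from 8 and 6 and comes back at 14. MeSeH and ZnCl2 convert 8 into [5,5-bis(methylselanyl)pent-1-yn-1-yl]trimethylsilane F7. n-BuLi cleaves one C–Se bond to give the smaller secondary carbanion [1-(methylselanyl)-5-(trimethylsilyl)pent-4-yn-1-yl]lithium F8. F8 adds to 6 to give the isolable (3aS,7aS)-4,4,7a-trimethyl-1-[1-(methylselanyl)-5-(trimethylsilyl)pent-4-yn-1-yl]octahydro-1H-inden-1-ol F9. TlOEt in CHCl3 (dichlorocarbene makes selenium a leaving group) triggers the cationic 1,2-shift of the quaternary carbon to give 14, with DBU equilibration at C-1 if needed.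

Step 6 (regioselective enol triflate). The risks are partial enolisation toward C-1 or epimerisation there. The fallback is a Shapiro route that avoids the triflate; it sets out from 14 and comes back at 17, which is desilylated as in step 7. 2,4,6-Triisopropylbenzenesulfonohydrazide with catalytic HCl in THF gives N'-[(1R,4aS,8aS)-5,5,8a-trimethyl-1-[4-(trimethylsilyl)but-3-yn-1-yl]octahydronaphthalen-2(1H)-ylidene]-2,4,6-triisopropylbenzenesulfonohydrazide F10. n-BuLi (2.2 equiv, THF, −78 → 0 °C) deprotonates on the methylene side and gives {(1S,4aS,8aR)-5,5,8a-trimethyl-1-[4-(trimethylsilyl)but-3-yn-1-yl]-1,4,4a,5,6,7,8,8a-octahydronaphthalen-2-yl}lithium F11, which is methylated with MeI to 17.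

**Further compounds**
F1 | step 1 | 2-methyl-3-(2-methylbut-3-en-2-yl)cyclopentan-1-one (racemic, cis/trans mixture) | CC1C(C(C)(C)C=C)CCC1=O
F2 | step 1 | (R)-trimethyl{[2-methyl-3-(2-methylbut-3-en-2-yl)cyclopent-1-en-1-yl]oxy}silane | C[Si](C)(C)OC1=C(C)[C@@H](C(C)(C)C=C)CC1
F3 | step 1 | lithium (R)-2-methyl-3-(2-methylbut-3-en-2-yl)cyclopent-1-en-1-olate | [Li+].[O-]C1=C(C)[C@@H](C(C)(C)C=C)CC1
F4 | step 1 | (2R,3R)-2-allyl-2-methyl-3-(2-methylbut-3-en-2-yl)cyclopentan-1-one | O=C1CC[C@H](C(C)(C)C=C)[C@]1(CC=C)C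
F5 | step 1 | (2S,3S)-2-allyl-2-methyl-3-(2-methylbut-3-en-2-yl)-1-{[(S)-N-methyl-S-phenylsulfonimidoyl]methyl}cyclopentan-1-ol | OC1(C[S@@](=O)(=NC)c2ccccc2)CC[C@@H](C(C)(C)C=C)[C@@]1(CC=C)C
F6 | step 1 | (2R,3R)-2-allyl-2-methyl-3-(2-methylbut-3-en-2-yl)-1-{[(S)-N-methyl-S-phenylsulfonimidoyl]methyl}cyclopentan-1-ol | OC1(C[S@@](=O)(=NC)c2ccccc2)CC[C@H](C(C)(C)C=C)[C@]1(CC=C)C
F7 | step 5 | [5,5-bis(methylselanyl)pent-1-yn-1-yl]trimethylsilane | C[Se]C([Se]C)CCC#C[Si](C)(C)C
F8 | step 5 | [1-(methylselanyl)-5-(trimethylsilyl)pent-4-yn-1-yl]lithium | [Li]C([Se]C)CCC#C[Si](C)(C)C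
F9 | step 5 | (3aS,7aS)-4,4,7a-trimethyl-1-[1-(methylselanyl)-5-(trimethylsilyl)pent-4-yn-1-yl]octahydro-1H-inden-1-ol | OC1(C([Se]C)CCC#C[Si](C)(C)C)CC[C@H]2C(C)(C)CCC[C@]12C
F10 | step 6 | N'-[(1R,4aS,8aS)-5,5,8a-trimethyl-1-[4-(trimethylsilyl)but-3-yn-1-yl]octahydronaphthalen-2(1H)-ylidene]-2,4,6-triisopropylbenzenesulfonohydrazide | CC(C)c1cc(C(C)C)c(S(=O)(=O)NN=C2CC[C@H]3C(C)(C)CCC[C@]3(C)[C@H]2CCC#C[Si](C)(C)C)c(C(C)C)c1
F11 | step 6 | {(1S,4aS,8aR)-5,5,8a-trimethyl-1-[4-(trimethylsilyl)but-3-yn-1-yl]-1,4,4a,5,6,7,8,8a-octahydronaphthalen-2-yl}lithium | [Li]C1=CC[C@H]2C(C)(C)CCC[C@]2(C)[C@H]1CCC#C[Si](C)(C)C
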